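The constants used here were chosen freely; the result is computed.

I decide to examine gamma, the flask charged at once, through the balance of one small charge, and to ask what that balance allows for the share.

| flask | starting material | partner | capture agent | protic impurity | remark | time |
|---|---|---|---|---|---|---|
| theta | 0.50 M | 0.750 M | 0.0500 M | 0.0250 M | a single well-mixed tank run continuously and read at steady state, 25 min in it on average |  |
| alpha | 0.50 M | 0.750 M (fed, over 25.0 min) | 0.0500 M | 0.0250 M | a stirred flask in which partner is dosed at a steady rate over 25.0 min without added volume, worked up at 25 min | 25 min |
| eta | 0.50 M (fed, over 25.0 min) | 0.750 M | 0.0500 M | 0.0250 M | a stirred flask in which starting material is dosed at a steady rate over 25.0 min without added volume, worked up at 25 min | 25 min |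
| gamma | 0.50 M | 0.750 M | 0.0500 M | 0.0250 M | a closed flask charged with all of it at once and left for 25 min | 25 min |

1. order of the set-ups by the share of target in all that became target or trapped intermediate, at the outlet or at the end, highest first (theta / alpha / eta / gamma)
2. share of target in all that became target or trapped intermediate, at the outlet or at the end, theta
3. share of target in all that became target or trapped intermediate, at the outlet or at the end, alpha
4. share of target in all that became target or trapped intermediate, at the outlet or at the end, eta
5. share of target in all that became target or trapped intermediate, at the outlet or at the end, gamma

- a doubled species enters its step squared and goes two at a time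
- the stated concentrations are those of everything mixed, before any reaction; amounts are the same in each set-up
- the feed brings no volume worth counting
- run time (alpha): 25 min

Which small charge? Protic impurity is the smallest, but at full partner its time is 1.75 s, far shorter than the run. So in gamma it just takes 0.0250 M off partner and leaves 0.725 M. The balance to write is that of capture agent, the limiting reagent of the trapping step.

What does it say? Capture agent falls at its constant times [open intermediate][capture agent], and target forms forward at its constant times [partner][open intermediate], so [open intermediate] cancels on dividing. Keep 1.11, the opening ratio: forward making of target over capture, at the start, after the impurity's toll. It is a momentary ratio of rates, not a constant, and it gives a share of 52.6% for the start. If x is the fraction of capture agent left, then with partner no higher than that start value and the forward step alone, target over trapped intermediate is at most the opening ratio times ln(1/x)/(1−x).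

And x? Counting converted starting material as open intermediate, with nothing lost from it, gives ln(1/x) = 3.77, so x = 2.31%. That overstates the exposure, which only raises the ceiling: a ratio of 4.28, a share of 81.1%.

Where is this weak? In the back step: its time, 17.6 min, is shorter than the run, so the ceiling can stand well above the flask. I commit to gamma between the starting share and that ceiling, and no tighter.

The forecast gives gamma > theta > alpha > eta, with theta 59% (56% to 62%), alpha 53% (49% to 57%), eta 52% (48% to 56%) and gamma 62% (58% to 65%), on the ground that “Capture agent is scarce and nearly used up in the flask runs”. Its gamma is a single number inside my bracket.

    open intermediate + capture agent → trapped intermediate (k1 = 0.00718 M⁻¹ s⁻¹)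
    partner + open intermediate ⇌ target (K2 = 0.58 M⁻¹, k2 = 5.49 × 10⁻⁴ M⁻¹ s⁻¹)
    partner + protic impurity → quenched reagent (k3 = 0.764 M⁻¹ s⁻¹)
    2 partner → homo product (k4 = 1.29 × 10⁻⁴ M⁻¹ s⁻¹)
    starting material → open intermediate (k5 = 0.00213 s⁻¹)

The simulation gives gamma > theta > alpha > eta: theta 58.9%, alpha 56.1%, eta 51.6%, gamma 61.7%, each inside the forecast's range, alpha 0.90 percentage points under its top. In gamma at 25.0 min, 4.92% of the capture agent is left, with target at 15.3% and trapped intermediate at 9.51%. Put into the opening ratio's ceiling, that amount gives 3.51, a share of 77.8%, and the flask stands below it.

Read gamma at 6.0 min: with 70% of the capture agent left, the same ceiling gives a ratio of 1.32, a share of 56.9%. The computed share there is 52.5%.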